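**Retrosynthetic overview**

1. Ring numbering of the target: C1 ketone, C2 =CH, C3 =C(OMe), C4 mixed ketal carbon, C5 CH2, C6 CH(allyl). The last step makes C1–C2 and C3–C4 together by a nickel-catalysed [4+2] insertion of methoxyacetylene into the C(=O)–C(ketal) bond of a 2,2-dioxygenated cyclobutanone.
2. Enabling feature: the C2=C3 enol ether is a masked ynol ether lying between ketone C1 and ketal C4. The remaining ring atoms C4–C5–C6–C1 are therefore a cyclobutane-1,2-dione monoketal, whose C1–C4 bond is strained and whose migrating carbon carries two oxygens.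
3. The cyclobutanone comes from the methyl enol ether of 3-allylcyclobutanone and 2-allyl-4,5-dimethoxyphenol by anti epoxidation and anti opening. The allyl stereocentre relays to the ketal carbon, and the relay carbinol becomes the C1 ketone.
4. Absolute configuration comes from chiral lithium amide desymmetrisation of 3-allylcyclobutanone (keteniminium [2+2] of N,N-dimethylacetamide with penta-1,4-diene). The phenol comes from O-allylation and Claisen rearrangement.
5. Order of ring formation: arene bought; cyclobutane in step 3; cyclohexenone by two-carbon ring expansion in step 9.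

Key step: step 9

Assumption: the sense of induction in step 4 is taken by analogy with 4-substituted cyclohexanones ((R,R)-amide giving the (S)-enol silane). Both antipodes of the amine are commercial, and the one that delivers the (S)-enol silane is the one to use. Methoxyacetylene is treated as not reliably purchasable and is made in step 8.

**Route**

Step 1
Reactants: 1 3,4-dimethoxyphenol; 2 allyl bromide
Product: 3 4-(allyloxy)-1,2-dimethoxybenzene
Conditions: K2CO3, acetone, reflux
Reagents that add atoms: none
Why: Williamson etherification (SN2 of the phenoxide on the allylic bromide) should proceed cleanly, and no stereocentre is involved.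

Step 2
Reactants: 3 4-(allyloxy)-1,2-dimethoxybenzene
Product: 4 2-allyl-4,5-dimethoxyphenol
Conditions: N,N-diethylaniline, 190 °C
Reagents that add atoms: none
Why: aromatic Claisen rearrangement ([3,3]-sigmatropic shift, then tautomerisation) should deliver the allyl group to the ortho carbon that is not flanked by a methoxy group.

Step 3
Reactants: 5 N,N-dimethylacetamide; 6 penta-1,4-diene
Product: 9 3-allylcyclobutan-1-one, via N,N-dimethylketeniminium triflate 7 (not isolated), via cyclobutaniminium triflate 8 (not isolated)
Conditions: Tf2O, 2,4,6-collidine, (CH2Cl)2, −20 °C; 6 (5 equiv), sealed tube, 60 °C; then H2O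
Reagents that add atoms: water, O
Why: keteniminium–alkene [2+2] cycloaddition (Ghosez reaction) should join the terminal CH2 of one alkene to the central keteniminium carbon, which places the allyl residue at C3, and hydrolysis of the iminium salt gives the prochiral ketone while the excess of diene suppresses reaction at the second alkene.

Step 4
Reactants: 9 3-allylcyclobutan-1-one
Product: 10 (S)-[(3-allylcyclobut-1-en-1-yl)oxy]triethylsilane
Conditions: lithium (R,R)-bis(1-phenylethyl)amide (from the amine and n-BuLi), Et3SiCl (internal quench), THF, −100 °C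
Reagents that add atoms: chlorotriethylsilane, CC[Si](Cl)(CC)CC
Why: enantioselective deprotonation of a prochiral 3-substituted cyclobutanone by a C2-symmetric chiral lithium amide with in situ O-silylation (desymmetrisation) should work because the base chooses one of the two enantiotopic α-methylene groups, and that choice fixes the configuration of the allyl-bearing carbon.

Step 5
Reactants: 10 (S)-[(3-allylcyclobut-1-en-1-yl)oxy]triethylsilane
Product: 12 (S)-3-allyl-1-methoxycyclobut-1-ene, via lithium enolate 11 (not isolated)
Conditions: MeLi, THF, 0 °C; then DMPU, MeOTf, −78 °C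
Reagents that add atoms: methyl trifluoromethanesulfonate, COS(=O)(=O)C(F)(F)F
Why: Si–O cleavage by MeLi releases the regiodefined lithium enolate without a proton source that could scramble it, and the hard electrophile in a dipolar aprotic medium should alkylate oxygen (enolate O-alkylation) without touching the stereocentre.

Step 6
Reactants: 12 (S)-3-allyl-1-methoxycyclobut-1-ene; 4 2-allyl-4,5-dimethoxyphenol
Product: 14 (1R,2R,4S)-4-allyl-2-(2-allyl-4,5-dimethoxyphenoxy)-2-methoxycyclobutan-1-ol, via epoxy ether 13 (not isolated)
Conditions: DMDO (1.0 equiv), acetone/CH2Cl2, −78 °C; then 4, −78 → −20 °C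
Reagents that add atoms: dimethyldioxirane, CC1(C)OO1
Why: chemoselective epoxidation of the electron-rich enol ether on the face anti to the adjacent allyl group, followed by trans opening of the strained epoxy ether at its acetal carbon by the phenol (as in the opening of glycal epoxides), should place the aryloxy group cis to the allyl group and so set the ketal stereocentre, the carbinol centre being sacrificial.

Step 7
Reactants: 14 (1R,2R,4S)-4-allyl-2-(2-allyl-4,5-dimethoxyphenoxy)-2-methoxycyclobutan-1-ol
Product: 15 (2R,4S)-4-allyl-2-(2-allyl-4,5-dimethoxyphenoxy)-2-methoxycyclobutan-1-one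
Conditions: Dess–Martin periodinane, NaHCO3, CH2Cl2, 0 °C → rt
Reagents that add atoms: none
Why: Dess–Martin oxidation of the secondary alcohol under buffered, non-basic conditions should leave the acid-labile mixed ketal, the epimerisable α-allyl centre and both alkenes intact.

Step 8
Reactants: 16 2-chloro-1,1-dimethoxyethane
Product: 18 methoxyacetylene (kept as a titrated toluene solution), via sodium methoxyacetylide 17 (not isolated)
Conditions: NaNH2 (3 equiv), liquid NH3, −33 °C; then cold brine, distilled into toluene at −78 °C
Reagents that add atoms: none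
Why: twofold base-induced elimination of the chloroacetal (loss of MeOH, then of HCl) should give the alkoxyacetylide, which is protonated on work-up, as in the standard preparation of alkoxyacetylenes.

Step 9
Reactants: 15 (2R,4S)-4-allyl-2-(2-allyl-4,5-dimethoxyphenoxy)-2-methoxycyclobutan-1-one; 18 methoxyacetylene
Product: 19 (4R,6S)-6-allyl-4-(2-allyl-4,5-dimethoxyphenoxy)-3,4-dimethoxycyclohex-2-en-1-one
Conditions: Ni(cod)2 (10 mol %), PCy3 (20 mol %), toluene, 18 (3 equiv) added over 6 h, 25 → 60 °C
Reagents that add atoms: none
Why: Proposed new method: zerovalent nickel should couple the strained, inductively activated ketone of 15 with the ynol ether by oxidative cyclisation (the unsubstituted, nucleophilic alkyne carbon bonds to the carbonyl carbon C1, nickel to the methoxy-bearing carbon), and the resulting spiro oxanickelacyclopentene of divalent nickel should undergo strain-driven β-carbon elimination of the ketal carbon C4 followed by C(sp2)–C(sp3) reductive elimination. The closest known reaction type is the Ni(cod)2/phosphine-catalysed intermolecular [4+2] insertion of internal alkynes into cyclobutanones, 3-azetidinones and 3-oxetanones, which has not been shown for ynol ethers or for a fully substituted, dioxygenated migrating carbon. The six-membered ring closes as a formal [4+2] two-carbon ring expansion, its last bond (C3–C4) being formed by reductive elimination from a seven-membered nickelacycle. No new stereocentre is created: C4 passes from carbon to nickel to carbon with retention in both organometallic steps, and C6 is never deprotonated under the neutral, aprotic conditions. The step needs three selectivities: alkyne orientation, secured by the polarisation of the ynol ether and its small terminal carbon; cleavage of C1–C4 and not C1–C6, expected because a ketal oxygen on C4 can chelate nickel in the oxanickelacycle and the two oxygens weaken the adjacent C–C bond and stabilise the α,α-dioxyalkyl nickel; and coupling in preference to alkyne oligomerisation or binding of the allyl groups, addressed by slow addition of 18 and by the much stronger binding of alkyne and ketone than of monosubstituted alkenes.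

**Compound list**

1 | 3,4-dimethoxyphenol | COc1ccc(O)cc1OC | starting material
2 | allyl bromide (3-bromoprop-1-ene) | C=CCBr | starting material
3 | 4-(allyloxy)-1,2-dimethoxybenzene | C=CCOc1ccc(OC)c(OC)c1 | intermediate
4 | 2-allyl-4,5-dimethoxyphenol | C=CCc1cc(OC)c(OC)cc1O | intermediate
5 | N,N-dimethylacetamide | CC(=O)N(C)C | starting material
6 | penta-1,4-diene | C=CCC=C | starting material
7 | N,N-dimethylketeniminium triflate | C=C=[N+](C)C.[O-]S(=O)(=O)C(F)(F)F | intermediate
8 | N-(3-allylcyclobutylidene)-N-methylmethanaminium triflate | C=CCC1CC(=[N+](C)C)C1.[O-]S(=O)(=O)C(F)(F)F | intermediate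
9 | 3-allylcyclobutan-1-one | C=CCC1CC(=O)C1 | intermediate
10 | (S)-[(3-allylcyclobut-1-en-1-yl)oxy]triethylsilane | CC[Si](CC)(CC)OC1=C[C@@H](CC=C)C1 | intermediate
11 | lithium (S)-3-allylcyclobut-1-en-1-olate | [Li+].[O-]C1=C[C@@H](CC=C)C1 | intermediate
12 | (S)-3-allyl-1-methoxycyclobut-1-ene | COC1=C[C@@H](CC=C)C1 | intermediate
13 | (1S,3S,4R)-3-allyl-1-methoxy-5-oxabicyclo[2.1.0]pentane (oxirane oxygen trans to the allyl group) | CO[C@]12C[C@H](CC=C)[C@H]1O2 | intermediate
14 | (1R,2R,4S)-4-allyl-2-(2-allyl-4,5-dimethoxyphenoxy)-2-methoxycyclobutan-1-ol (aryloxy cis to allyl, hydroxyl trans to both) | C=CCc1cc(OC)c(OC)cc1O[C@]1(OC)C[C@H](CC=C)[C@H]1O | intermediate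
15 | (2R,4S)-4-allyl-2-(2-allyl-4,5-dimethoxyphenoxy)-2-methoxycyclobutan-1-one | C=CCc1cc(OC)c(OC)cc1O[C@]1(OC)C[C@H](CC=C)C1=O | intermediate
16 | 2-chloro-1,1-dimethoxyethane | COC(CCl)OC | starting material
17 | sodium methoxyacetylide | [Na+].[C-]#COC | intermediate
18 | methoxyacetylene (methoxyethyne) | C#COC | intermediate
19 | (4R,6S)-6-allyl-4-(2-allyl-4,5-dimethoxyphenoxy)-3,4-dimethoxycyclohex-2-en-1-one | C=CCc1cc(OC)c(OC)cc1O[C@]1(OC)C[C@H](CC=C)C(=O)C=C1OC | target

**Step count and risks**

Total steps: 9. Longest linear sequence: 6 (steps 3, 4, 5, 6, 7, 9); steps 1–2 and step 8 are side branches.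

Steps most likely to fail:

1. Step 9. The β-carbon elimination may take the C1–C6 bond and not the hindered C1–C4 bond, or the terminal ynol ether may oligomerise on nickel faster than it couples with the ketone. The fallback uses known chemistry, sets out from 4 and comes back at 19; it gives up the ring expansion and obtains the absolute configuration by resolution.
 - Commercial 4-bromo-3-methoxyphenol is O-allylated with 2 (K2CO3, acetone) to 4-(allyloxy)-1-bromo-2-methoxybenzene F1.
 - Ullmann etherification of 4 with F1 (CuI, picolinic acid, K3PO4, DMSO, 90 °C) should give 1-allyl-2-[4-(allyloxy)-2-methoxyphenoxy]-4,5-dimethoxybenzene F2.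
 - Aromatic Claisen rearrangement (N,N-diethylaniline, 190 °C) should move the O-allyl group to the free ortho carbon and give 2-allyl-4-(2-allyl-4,5-dimethoxyphenoxy)-5-methoxyphenol F3.
 - Oxidative dearomatisation with PhI(OAc)2 in MeOH at 0 °C should give racemic 2-allyl-4-(2-allyl-4,5-dimethoxyphenoxy)-4,5-dimethoxycyclohexa-2,5-dien-1-one F4.
 - 1,4-Reduction of the non-oxygenated enone with LiBH(s-Bu)3 (THF, −78 °C) and kinetic protonation of the enolate anti to the aryloxy group should give racemic (4R*,6S*)-6-allyl-4-(2-allyl-4,5-dimethoxyphenoxy)-3,4-dimethoxycyclohex-2-en-1-one F5.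
 - Chromatography on a chiral stationary phase then separates 19 from its enantiomer.

2. Step 5. C-methylation of the enolate may compete with O-methylation, and proton exchange may scramble the enolate, which here means racemisation. The fallback sets out from 10 and comes back at 14 without a methyl enol ether.
 - Rubottom oxidation of 10 with DMDO (CH2Cl2, −78 → 0 °C; epoxidation anti to allyl, then silyl shift) should give (2R,3S)-3-allyl-2-(triethylsilyloxy)cyclobutan-1-one F6.
 - Aprotic ketalisation (MeOSiMe3, catalytic Me3SiOTf, CH2Cl2, −78 °C) should give [(1R,4S)-4-allyl-2,2-dimethoxycyclobutoxy]triethylsilane F7.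
 - Me3SiOTf-catalysed exchange of one methoxy group for phenol 4 at −78 °C, with attack on the oxocarbenium ion anti to the neighbouring silyloxy group, should give {[(1R,2R,4S)-4-allyl-2-(2-allyl-4,5-dimethoxyphenoxy)-2-methoxycyclobutyl]oxy}triethylsilane F8.
 - Bu4NF in THF removes the silyl group and returns to 14.

3. Step 6. The strained epoxy ether may ring-contract or rearrange before the phenol captures it, the electron-rich phenol may be oxidised by the dioxirane, or the phenol may attack through carbon. The fallback sets out from 12, avoids an epoxide and comes back at 15.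
 - Sulfenyl-etherification with PhSCl (CH2Cl2, −78 °C), then 4 and i-Pr2NEt, forms the episulfonium ion anti to allyl and opens it anti with the phenol. It should give [(1R,2R,4S)-4-allyl-2-(2-allyl-4,5-dimethoxyphenoxy)-2-methoxycyclobutyl](phenyl)sulfane F9.
 - mCPBA (1 equiv, −78 °C) should give the sulfoxide (1R,2R,4S)-4-allyl-2-(2-allyl-4,5-dimethoxyphenoxy)-2-methoxy-1-(phenylsulfinyl)cyclobutane F10.
 - Pummerer rearrangement ((CF3CO)2O, 2,6-lutidine, 0 °C; then aqueous NaHCO3) unmasks the ketone and rejoins the route at 15.

**Further compounds**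

F1 | step 9 | 4-(allyloxy)-1-bromo-2-methoxybenzene | C=CCOc1ccc(Br)c(OC)c1
F2 | step 9 | 1-allyl-2-[4-(allyloxy)-2-methoxyphenoxy]-4,5-dimethoxybenzene | C=CCOc1ccc(Oc2cc(OC)c(OC)cc2CC=C)c(OC)c1
F3 | step 9 | 2-allyl-4-(2-allyl-4,5-dimethoxyphenoxy)-5-methoxyphenol | C=CCc1cc(Oc2cc(OC)c(OC)cc2CC=C)c(OC)cc1O
F4 | step 9 | racemic 2-allyl-4-(2-allyl-4,5-dimethoxyphenoxy)-4,5-dimethoxycyclohexa-2,5-dien-1-one | C=CCC1=CC(OC)(Oc2cc(OC)c(OC)cc2CC=C)C(OC)=CC1=O
F5 | step 9 | racemic (4R*,6S*)-6-allyl-4-(2-allyl-4,5-dimethoxyphenoxy)-3,4-dimethoxycyclohex-2-en-1-one (racemate of 19) | C=CCc1cc(OC)c(OC)cc1OC1(OC)CC(CC=C)C(=O)C=C1OC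
F6 | step 5 | (2R,3S)-3-allyl-2-(triethylsilyloxy)cyclobutan-1-one | O=C1C[C@H](CC=C)[C@H]1O[Si](CC)(CC)CC
F7 | step 5 | [(1R,4S)-4-allyl-2,2-dimethoxycyclobutoxy]triethylsilane | COC1(OC)C[C@H](CC=C)[C@H]1O[Si](CC)(CC)CC
F8 | step 5 | {[(1R,2R,4S)-4-allyl-2-(2-allyl-4,5-dimethoxyphenoxy)-2-methoxycyclobutyl]oxy}triethylsilane | C=CCc1cc(OC)c(OC)cc1O[C@]1(OC)C[C@H](CC=C)[C@H]1O[Si](CC)(CC)CC
F9 | step 6 | [(1R,2R,4S)-4-allyl-2-(2-allyl-4,5-dimethoxyphenoxy)-2-methoxycyclobutyl](phenyl)sulfane | C=CCc1cc(OC)c(OC)cc1O[C@]1(OC)C[C@H](CC=C)[C@H]1Sc1ccccc1
F10 | step 6 | (1R,2R,4S)-4-allyl-2-(2-allyl-4,5-dimethoxyphenoxy)-2-methoxy-1-(phenylsulfinyl)cyclobutane (mixture at sulfur) | C=CCc1cc(OC)c(OC)cc1O[C@]1(OC)C[C@H](CC=C)[C@H]1S(=O)c1ccccc1
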